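## Compound numbers used throughout

1 4-bromo-2-methoxyphenol · 2 its pivalate · 3 propargyl alcohol · 4 aryl propynol · 5 MOM ether of 4 · 6 Z-alkene · 7 cis-epoxide (key-step precursor) · 8 4-iodo-3-methoxybenzaldehyde (key-step precursor) · 9 dihydrobenzofuran aldehyde (key-step product) · 10 3,5-dihydroxybenzyl alcohol · 11 bis-MOM benzyl alcohol · 12 benzyl bromide · 13 benzyl phosphonate · 14 fully protected stilbene · 15 ring B pivalate of the target · 16 gnetofuran A

## Analysis of the target

Gnetofuran A (16) is a 2,3-dihydrobenzofuran: ring A is fused through C3a and C7a to the dihydrofuran ring (O1, C2, C3). C2 carries the guaiacyl ring B, C3 a hydroxymethyl group, C7 a methoxy group, and C5 an (E)-ethenyl bridge to the resorcinol ring C. There are two stereocentres, C2 (R) and C3 (S); they are adjacent and trans across the five-membered ring, so the task is absolute control of one trans pair. The ring B hydroxyl is para to the benzylic C2–O1 bond, so acid (ionisation) or oxidants and strong base (quinone methide formation) can open the ring, epimerise C2 or dehydrogenate C2–C3 to the benzofuran. The electron-rich stilbene is sensitive to strong acid, light and oxidants, and the resorcinol ring is easily alkylated by formaldehyde equivalents. The difficulty is therefore to set C2 and C3 absolutely in a ring that can ionise or aromatise, and to carry three phenols and a primary alcohol to an endgame mild enough for the product. The plan rests on one feature: the adjacent ring A carbons C3a and C7a are bonded to C3 and to O1, the two ends of the unit C3–C2–O1, and if O1 is also joined to C3 this unit is an oxirane. Ring A fits that reading: C7a is flanked by the methoxy-bearing C7 and by C3a, and the C5 substituent is para to C7a.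

## Retrosynthetic reasoning

**16 ← 15 ← 14 (protecting groups).** The last two operations only break O–protecting-group bonds. The ring B oxygen is kept as a pivalate until the very end and the three methoxymethyl groups (one aliphatic, two on ring C) are removed first. The aliphatic acetal needs the most acid, and while ring B still carries an acyloxy group the C2–O1 bond cannot ionise. The final ester methanolysis is then a room-temperature, weakly basic step that the free natural product should tolerate.

**14 ← 9 + 13 (stilbene C=C).** Cutting the C5-bridge double bond gives aldehyde 9 and phosphonate 13. This is the only cut that joins ring C in one step with reliable E geometry and without touching C2 or C3. The forward olefination must use a base that does not attack the aryl pivalate.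

**13 ← 12 ← 11 ← 10 (ring C).** The C–P bond comes from a benzylic bromide, which comes from the benzylic alcohol. Only the two phenols of 10 need masking, as acetals that leave together with the aliphatic one.

**9 ← 7 + 8 (key disconnection: C3–C3a and C7a–O1).** Both bonds from ring A to the heterocycle are cut at once, giving aryl iodide 8 and cis-epoxide 7. Cutting here removes the ring and traces both stereocentres back to one epoxide; no other pair of cuts gives two fragments of similar size with all stereochemistry in one of them. Forward, the ortho C–H of 8 must be alkylated by the CH2OMOM-bearing epoxide carbon with inversion, and the liberated alkoxide must then close on the iodine-bearing carbon. This is a Catellani-type reaction (palladium with a strained bicyclic alkene as transient mediator). One inversion at C3 and retention at C2 convert a cis-epoxide into the trans ring. Three design decisions serve this step: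
- Ring B carries an acyloxy group and not an alkoxy or acetal group. The aryl ring is then non-donating, so the benzylic C–O bond of 7 should not ionise, rearrange or invite attack at the wrong carbon.
- The primary oxygen is a methoxymethyl ether. It is small next to the carbon that must be attacked, and it cannot migrate to the alkoxide set free in the annulation, as an ester could.
- C5 enters as a formyl group. It is para to iodine, where it should speed both oxidative addition and the final C–O bond formation. It also removes any hydride step after the annulation, which would strip the pivalate.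

**7 ← 6 ← 5 ← 4 ← 2 + 3 ← 1 (the epoxide).** The two C–O bonds of the oxirane are cut back to Z-alkene 6; a chiral manganese–salen oxo-transfer catalyst suits cis-disubstituted aryl alkenes and sets both stereocentres of the target. The Z-alkene comes from alkyne 5 by syn semi-hydrogenation. The aryl–alkynyl bond is cut to bromide 2 and propargyl alcohol 3, and 2 is the pivalate of 1.

## Alternatives that were turned down

**Alternative 1:** The C3–C3a bond is made by a 1,2-shift of the ring A carbon within the enantiopure flavanone A1. With PhI(OAc)2, HC(OMe)3 and H2SO4 the pyranone contracts to the trans dihydrobenzofuran ester A2, the former carbonyl carbon becoming the C3 ester.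
- For: the ring contraction is an established reaction of flavanones, so on precedent this route is stronger than the chosen one. C2 is already present in A1, there is no regiochemical question, and the C5 bromide is a ready handle for a later Heck coupling.
- Against: A1 must be a single enantiomer, yet flavanones racemise by reversible retro-oxa-Michael opening, and the strongly acidic conditions put C2 at risk. Enantioselective access to A1 is a multi-step sequence of its own. A2 has C3 at the ester oxidation level with an acidic C3–H β to O1, so E1cB opening can erase C2. Reduction to CH2OH needs a hydride that also removes the pivalate. Migration of ring B instead of ring A, or simple dehydrogenation, can compete.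
- Comparison: the chosen route forms both ring bonds in one convergent step from two simple fragments, with C3 already at the alcohol oxidation level and no enolisable centre. In exchange it accepts an unprecedented key step.

**Alternative 2:** The O1–C2 bond is disconnected. Ag2O oxidises the 4-hydroxy-3-methoxybenzyl unit of bis-phenol A3 to the para-quinone methide A4, and the ring A phenol adds to its exocyclic carbon to give A5, trans to the existing C3 centre.
- For: the closure is mild and biomimetic, the reactivity is well understood, and the trans outcome matches the thermodynamic preference. In mildness and predictability of each bond formation it is stronger than the chosen route.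
- Against: all absolute stereochemistry sits in the C3 centre of A3, which must be installed earlier by auxiliary-controlled or catalytic asymmetric chemistry on a ring A arylacetic acid derivative that is not commercial, so the linear sequence is long. The C2 configuration is only substrate-controlled. The ring A phenol is deactivated by the para ester. A5 contains a free guaiacyl phenol with a benzylic C2–H, so the same oxidant can attack the product.
- Comparison: the chosen route transfers both centres stereospecifically from one catalytic asymmetric epoxidation and is much shorter.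

**Alternative 3:** The C3–C3a bond is disconnected to the chiral allyl aryl ether A6. With Bu3SnH and Et3B under O2 the aryl radical cyclises 5-exo onto the vinyl group; the primary radical is captured by O2 and, after PPh3, appears as the CH2OH group of A7.
- For: the connectivity of the new C–C bond is unambiguous, the reaction type is known, and C5 is already at the aldehyde oxidation level. On certainty of regiochemistry it is stronger than the chosen route.
- Against: A6 is an aryl ether at a carbon that is both allylic and benzylic to an electron-rich ring, so making and keeping it enantiopure is delicate (ionisation, allylic transposition). C3 is set only by kinetic diastereoselection in the cyclisation. Oxygen capture competes with hydrogen abstraction. Stoichiometric tin is needed and the sequence is longer.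
- Comparison: the chosen route offers stereospecific transfer to C3 and fewer steps. This alternative is kept as the reserve for the key step.

Key step: step 6

Assumption: the (S,S)-manganese–salen catalyst is taken to epoxidise 6 with the facial sense it shows for cis-β-methylstyrene, which corresponds to the (2S,3R)-epoxide 7; if the sense proved opposite, the (R,R)-catalyst would be used.
Remark: 1, 3, 8 and 10 are taken to be commercial.

## Route

Step 1
Reactants: 1 4-bromo-2-methoxyphenol
Product: 2 4-bromo-2-methoxyphenyl 2,2-dimethylpropanoate (pivalate)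
Conditions: PivCl, Et3N, DMAP (cat.), CH2Cl2, 0 °C → rt
Reagents that add atoms: pivaloyl chloride, CC(C)(C)C(Cl)=O
Why: DMAP-catalysed acylation of a phenol; the pivalate is chosen because it makes ring B non-donating at the future epoxide stage and resists amines, hypochlorite and carbonate.

Step 2
Reactants: 2 4-bromo-2-methoxyphenyl 2,2-dimethylpropanoate; 3 prop-2-yn-1-ol (propargyl alcohol)
Product: 4 4-(3-hydroxyprop-1-yn-1-yl)-2-methoxyphenyl 2,2-dimethylpropanoate
Conditions: PdCl2(PhCN)2 (cat.), [(t-Bu)3PH]BF4 (cat.), CuI (cat.), i-Pr2NH, 1,4-dioxane, rt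
Reagents that add atoms: none
Why: Sonogashira coupling; the bulky trialkylphosphine system couples aryl bromides at room temperature and the hindered amine should not aminolyse the aryl ester.

Step 3
Reactants: 4 4-(3-hydroxyprop-1-yn-1-yl)-2-methoxyphenyl 2,2-dimethylpropanoate
Product: 5 2-methoxy-4-[3-(methoxymethoxy)prop-1-yn-1-yl]phenyl 2,2-dimethylpropanoate
Conditions: MOMCl, i-Pr2NEt, CH2Cl2, 0 °C → rt
Reagents that add atoms: chloromethyl methyl ether, COCCl
Why: O-alkylation of a primary alcohol (Williamson-type acetal formation); the MOM ether is small and cannot migrate or participate in the later annulation.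

Step 4
Reactants: 5 2-methoxy-4-[3-(methoxymethoxy)prop-1-yn-1-yl]phenyl 2,2-dimethylpropanoate
Product: 6 2-methoxy-4-[(1Z)-3-(methoxymethoxy)prop-1-en-1-yl]phenyl 2,2-dimethylpropanoate
Conditions: H2 (1 atm), Pd/CaCO3 poisoned with Pb(OAc)2 (Lindlar catalyst), quinoline, EtOAc, rt
Reagents that add atoms: none
Why: Lindlar semi-hydrogenation; syn delivery of hydrogen on the poisoned palladium surface should give the Z-alkene, and quinoline holds back over-reduction.

Step 5
Reactants: 6 2-methoxy-4-[(1Z)-3-(methoxymethoxy)prop-1-en-1-yl]phenyl 2,2-dimethylpropanoate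
Product: 7 2-methoxy-4-[(2S,3R)-3-[(methoxymethoxy)methyl]oxiran-2-yl]phenyl 2,2-dimethylpropanoate (cis-epoxide)
Conditions: (S,S)-N,N'-bis(3,5-di-tert-butylsalicylidene)-1,2-cyclohexanediaminomanganese chloride [(S,S)-(salen)MnCl] (cat.), 4-phenylpyridine N-oxide (cat.), NaOCl (aq., pH 11.3 phosphate buffer), CH2Cl2, 0 °C
Reagents that add atoms: sodium hypochlorite, [Na+].[O-]Cl
Why: Jacobsen–Katsuki epoxidation with a chiral salen complex of trivalent manganese, for which cis-disubstituted aryl alkenes are the best substrate class; oxygen is transferred to one enantioface so that the Z geometry becomes the cis-epoxide and both stereocentres of the target are set here. The N-oxide additive and low temperature should suppress the stepwise pathway that leaks to trans-epoxide.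

Step 6
Reactants: 7 2-methoxy-4-[(2S,3R)-3-[(methoxymethoxy)methyl]oxiran-2-yl]phenyl 2,2-dimethylpropanoate; 8 4-iodo-3-methoxybenzaldehyde
Product: 9 4-[(2R,3S)-5-formyl-7-methoxy-3-[(methoxymethoxy)methyl]-2,3-dihydro-1-benzofuran-2-yl]-2-methoxyphenyl 2,2-dimethylpropanoate
Conditions: Pd(OAc)2 (10 mol %), P(2-furyl)3 (25 mol %), norbornene (1.5 equiv), Cs2CO3 (2.5 equiv), 1,4-dioxane, 100 °C, argon
Reagents that add atoms: none
Why: Proposed new method: zerovalent palladium should insert into the C–I bond of 8, norbornene should insert into the aryl–palladium bond, and carbonate-assisted palladation of the only free ortho C–H (the future C3a) should give the five-membered aryl–norbornyl palladacycle of divalent palladium. This electron-rich palladacycle is expected to open epoxide 7 by SN2-type oxidative addition at the carbon bearing CH2OMOM, anti to its C–O bond, giving an alkoxide of tetravalent palladium; C(sp2)–C(sp3) reductive elimination then forms C3–C3a, and β-carbon elimination expels norbornene because the arene now has two ortho substituents. The resulting six-membered aryl palladium alkoxide of divalent palladium closes the dihydrofuran ring by C7a–O1 reductive elimination, which the para-formyl group should accelerate, and returns zerovalent palladium. The closest known reaction type is the palladium/norbornene (Catellani) annulation of ortho-substituted aryl iodides with terminal epoxides to 2-substituted 2,3-dihydrobenzofurans; the extension is to a 1,2-disubstituted epoxide, that is, to attack at a secondary carbon. No stereocentre is created: C2 keeps its C–O bond and configuration, C3 is inverted once in the SN2 step and retained in the reductive elimination, so the cis-(2S,3R)-epoxide should be translated stereospecifically into the trans-(2R,3S) ring. The step needs regioselectivity for the non-benzylic epoxide carbon; the steric demand of the palladacycle (which attacks terminal aryl epoxides at the non-benzylic carbon) should favour it, and the pivaloyloxy group keeps the benzylic C–O bond from ionising or rearranging. Site selectivity on ring A is fixed by the C7 methoxy group, which blocks the second ortho position.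

Step 7
Reactants: 10 3,5-dihydroxybenzyl alcohol
Product: 11 [3,5-bis(methoxymethoxy)phenyl]methanol
Conditions: MOMCl (2.2 equiv), K2CO3, acetone, 0 °C → rt
Reagents that add atoms: chloromethyl methyl ether, COCCl
Why: Williamson-type O-alkylation; carbonate deprotonates the two phenols but not the benzylic alcohol, so only the phenoxides should be alkylated.

Step 8
Reactants: 11 [3,5-bis(methoxymethoxy)phenyl]methanol
Product: 12 1-(bromomethyl)-3,5-bis(methoxymethoxy)benzene
Conditions: CBr4, PPh3, CH2Cl2, 0 °C
Reagents that add atoms: carbon tetrabromide, BrC(Br)(Br)Br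
Why: Appel bromination under neutral conditions, which leaves the acid-labile aryl MOM ethers intact.

Step 9
Reactants: 12 1-(bromomethyl)-3,5-bis(methoxymethoxy)benzene
Product: 13 diethyl {[3,5-bis(methoxymethoxy)phenyl]methyl}phosphonate
Conditions: P(OEt)3 (neat), 130 °C
Reagents that add atoms: triethyl phosphite, CCOP(OCC)OCC
Why: Michaelis–Arbuzov reaction of a benzylic bromide.

Step 10
Reactants: 9 4-[(2R,3S)-5-formyl-7-methoxy-3-[(methoxymethoxy)methyl]-2,3-dihydro-1-benzofuran-2-yl]-2-methoxyphenyl 2,2-dimethylpropanoate; 13 diethyl {[3,5-bis(methoxymethoxy)phenyl]methyl}phosphonate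
Product: 14 4-[(2R,3S)-5-{(E)-2-[3,5-bis(methoxymethoxy)phenyl]ethenyl}-7-methoxy-3-[(methoxymethoxy)methyl]-2,3-dihydro-1-benzofuran-2-yl]-2-methoxyphenyl 2,2-dimethylpropanoate
Conditions: 13, NaN(SiMe3)2 (slight deficit to 13), THF, 0 °C; then 9, 0 °C → rt, light excluded
Reagents that add atoms: none
Why: Horner–Wadsworth–Emmons olefination; benzylic phosphonate anions add reversibly to aryl aldehydes and eliminate to the E-stilbene. The hindered amide base should spare the aryl pivalate, and neither C2–H nor C3–H is acidic enough to be touched.

Step 11
Reactants: 14 4-[(2R,3S)-5-{(E)-2-[3,5-bis(methoxymethoxy)phenyl]ethenyl}-7-methoxy-3-[(methoxymethoxy)methyl]-2,3-dihydro-1-benzofuran-2-yl]-2-methoxyphenyl 2,2-dimethylpropanoate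
Product: 15 4-[(2R,3S)-5-[(E)-2-(3,5-dihydroxyphenyl)ethenyl]-3-(hydroxymethyl)-7-methoxy-2,3-dihydro-1-benzofuran-2-yl]-2-methoxyphenyl 2,2-dimethylpropanoate
Conditions: HCl (ca. 2 M) in MeOH, 45 °C, argon, light excluded
Reagents that add atoms: none
Why: Acid-catalysed acetal exchange removes the three MOM groups, methanol trapping the methoxymethyl cation so that the resorcinol ring is not alkylated. The pivaloyloxy group still on ring B keeps the C2–O1 bond from ionising while the slow aliphatic acetal is cleaved; any methanolysis of the pivalate at this stage only leads on to 16.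

Step 12
Reactants: 15 4-[(2R,3S)-5-[(E)-2-(3,5-dihydroxyphenyl)ethenyl]-3-(hydroxymethyl)-7-methoxy-2,3-dihydro-1-benzofuran-2-yl]-2-methoxyphenyl 2,2-dimethylpropanoate
Product: 16 gnetofuran A, 5-[(E)-2-[(2R,3S)-2-(4-hydroxy-3-methoxyphenyl)-3-(hydroxymethyl)-7-methoxy-2,3-dihydro-1-benzofuran-5-yl]ethenyl]benzene-1,3-diol
Conditions: K2CO3, MeOH (degassed), rt, argon; then aq. NH4Cl
Reagents that add atoms: none
Why: Base-catalysed transesterification of the aryl pivalate; at room temperature the ring B phenoxide should not open the C2–O1 bond, and exclusion of oxygen protects the phenols and the stilbene.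

## Compound list

1 | 4-bromo-2-methoxyphenol | COc1cc(Br)ccc1O | starting material
2 | 4-bromo-2-methoxyphenyl 2,2-dimethylpropanoate | COc1cc(Br)ccc1OC(=O)C(C)(C)C | intermediate
3 | prop-2-yn-1-ol (propargyl alcohol) | C#CCO | starting material
4 | 4-(3-hydroxyprop-1-yn-1-yl)-2-methoxyphenyl 2,2-dimethylpropanoate | COc1cc(C#CCO)ccc1OC(=O)C(C)(C)C | intermediate
5 | 2-methoxy-4-[3-(methoxymethoxy)prop-1-yn-1-yl]phenyl 2,2-dimethylpropanoate | COCOCC#Cc1ccc(OC(=O)C(C)(C)C)c(OC)c1 | intermediate
6 | 2-methoxy-4-[(1Z)-3-(methoxymethoxy)prop-1-en-1-yl]phenyl 2,2-dimethylpropanoate | COCOC/C=C\c1ccc(OC(=O)C(C)(C)C)c(OC)c1 | intermediate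
7 | 2-methoxy-4-[(2S,3R)-3-[(methoxymethoxy)methyl]oxiran-2-yl]phenyl 2,2-dimethylpropanoate (cis) | CC(C)(C)C(=O)Oc1ccc([C@H]2[C@@H](COCOC)O2)cc1OC | intermediate
8 | 4-iodo-3-methoxybenzaldehyde | COc1cc(C=O)ccc1I | starting material
9 | 4-[(2R,3S)-5-formyl-7-methoxy-3-[(methoxymethoxy)methyl]-2,3-dihydro-1-benzofuran-2-yl]-2-methoxyphenyl 2,2-dimethylpropanoate | CC(C)(C)C(=O)Oc1ccc([C@@H]2Oc3c(OC)cc(C=O)cc3[C@H]2COCOC)cc1OC | intermediate
10 | 3,5-dihydroxybenzyl alcohol | OCc1cc(O)cc(O)c1 | starting material
11 | [3,5-bis(methoxymethoxy)phenyl]methanol | COCOc1cc(CO)cc(OCOC)c1 | intermediate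
12 | 1-(bromomethyl)-3,5-bis(methoxymethoxy)benzene | COCOc1cc(CBr)cc(OCOC)c1 | intermediate
13 | diethyl {[3,5-bis(methoxymethoxy)phenyl]methyl}phosphonate | CCOP(=O)(Cc1cc(OCOC)cc(OCOC)c1)OCC | intermediate
14 | 4-[(2R,3S)-5-{(E)-2-[3,5-bis(methoxymethoxy)phenyl]ethenyl}-7-methoxy-3-[(methoxymethoxy)methyl]-2,3-dihydro-1-benzofuran-2-yl]-2-methoxyphenyl 2,2-dimethylpropanoate | CC(C)(C)C(=O)Oc1ccc([C@@H]2Oc3c(OC)cc(/C=C/c4cc(OCOC)cc(OCOC)c4)cc3[C@H]2COCOC)cc1OC | intermediate
15 | 4-[(2R,3S)-5-[(E)-2-(3,5-dihydroxyphenyl)ethenyl]-3-(hydroxymethyl)-7-methoxy-2,3-dihydro-1-benzofuran-2-yl]-2-methoxyphenyl 2,2-dimethylpropanoate | CC(C)(C)C(=O)Oc1ccc([C@@H]2Oc3c(OC)cc(/C=C/c4cc(O)cc(O)c4)cc3[C@H]2CO)cc1OC | intermediate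
16 | gnetofuran A, 5-[(E)-2-[(2R,3S)-2-(4-hydroxy-3-methoxyphenyl)-3-(hydroxymethyl)-7-methoxy-2,3-dihydro-1-benzofuran-5-yl]ethenyl]benzene-1,3-diol | COc1cc([C@@H]2Oc3c(OC)cc(/C=C/c4cc(O)cc(O)c4)cc3[C@H]2CO)ccc1O | target

## Step count and least certain steps

Total: 12 steps. Longest linear sequence: 9 steps (steps 1–6 and 10–12); the phosphonate branch (steps 7–9) is three steps.

**Step 6 (key step).** The most likely failure is that the palladacycle does not undergo oxidative addition at a secondary epoxide carbon. It would then be consumed by ortho-arylation with a second molecule of 8 or by reductive elimination onto the norbornyl carbon. Next most likely is opening at the benzylic carbon, which is intrinsically the more reactive terminus, whereas the desired carbon is deactivated by its neighbouring C–O bond; this would give the regioisomeric ring. Further drains are palladium-mediated isomerisation of the epoxide to a ketone, β-hydride elimination of the benzylic palladium alkoxide before C–O bond formation, and loss of the pivalate, after which the ring B phenoxide would open the epoxide.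

The fallback uses known chemistry (aryl radical cyclisation with oxygenation); it sets out from bromide 2 and returns at 9. Stille coupling of 2 with (E)-3-(tributylstannyl)prop-2-en-1-ol (Pd(PPh3)4, toluene, 100 °C) would give 4-[(1E)-3-hydroxyprop-1-en-1-yl]-2-methoxyphenyl 2,2-dimethylpropanoate F1. Methyl chloroformate and pyridine convert it to the allylic methyl carbonate F2. Iridium-catalysed asymmetric allylic etherification of F2 ([Ir(cod)Cl]2, chiral phosphoramidite of the enantiomeric series that gives the R ether, THF, 50 °C) with the sodium phenoxide of commercial 4-hydroxy-3-iodo-5-methoxybenzaldehyde (COc1cc(C=O)cc(I)c1O) would give the branched (R)-allyl aryl ether F3. Its formyl group is masked as the dioxolane F4 (1,2-bis(trimethylsilyloxy)ethane, Me3SiOTf cat., CH2Cl2, −78 °C). Bu3SnH and Et3B under air then generate the aryl radical at the future C3a. It cyclises 5-exo onto the vinyl group through a chair-like transition state with ring B pseudo-equatorial, forming C3–C3a trans to ring B. The primary radical is captured by O2 as the hydroperoxide F5 (not isolated), which PPh3 reduces in the flask to the alcohol F6. MOMCl and i-Pr2NEt give the ether F7, and mild hydrolysis of the dioxolane (PPTS, acetone/water, rt) returns the route to 9.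

**Step 5 (epoxidation).** Enantiofacial discrimination may be lower for a CH2OMOM-substituted Z-styrene than for the methyl prototype, and the stepwise radical pathway with C–C rotation can leak to the trans-epoxide, which would have to be removed. The fallback sets out from alkynol 4 and returns at 7, replacing steps 3–5. Lindlar semi-hydrogenation of 4 gives the Z-allylic alcohol F8. Sharpless asymmetric epoxidation (Ti(Oi-Pr)4, D-(−)-diethyl tartrate, t-BuOOH, 4 Å molecular sieves, CH2Cl2, −20 °C) would give the cis-epoxy alcohol F9; by the face rule of the titanium–tartrate system it should have the configuration of 7. MOMCl and i-Pr2NEt then give 7.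

**Step 11 (acidic removal of three MOM groups).** The aliphatic acetal is slow to cleave, and the prolonged acid treatment may protonate the electron-rich stilbene (addition of methanol, cyclisation onto the resorcinol ring) or strip the pivalate early. The fallback sets out from 9 and returns at 15. The aliphatic MOM ether is cleaved first, at the stage of 9 where neither stilbene nor resorcinol is present (aq. HCl, THF, 40 °C), to give the hydroxy aldehyde F10. Horner–Wadsworth–Emmons olefination of F10 with an excess of lithiated 13 (LiN(SiMe3)2, THF, −78 → 0 °C; the first equivalent is consumed by the hydroxyl group) gives the stilbene F11. Its two aryl MOM ethers are then removed under much milder conditions (dilute HCl in MeOH, rt) to reach 15.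

**Step 4 (semi-hydrogenation).** Over-reduction to the saturated ether and Z → E isomerisation on the catalyst are the risks, because the aryl-conjugated alkyne and the derived styrene both bind palladium well. The fallback sets out from 5 and returns at 6 without any new compound: a copper hydride semi-reduction (Cu(OAc)2, Xantphos, polymethylhydrosiloxane, t-BuOH, toluene, rt), in which syn hydrocupration of the alkyne and protonolysis of the vinyl–copper bond give the Z-alkene and the alkene is not reduced further.

## Further compounds

F1 | step 6 | 4-[(1E)-3-hydroxyprop-1-en-1-yl]-2-methoxyphenyl 2,2-dimethylpropanoate | COc1cc(/C=C/CO)ccc1OC(=O)C(C)(C)C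
F2 | step 6 | methyl (2E)-3-[3-methoxy-4-(2,2-dimethylpropanoyloxy)phenyl]prop-2-en-1-yl carbonate | COC(=O)OC/C=C/c1ccc(OC(=O)C(C)(C)C)c(OC)c1
F3 | step 6 | 4-[(1R)-1-(4-formyl-2-iodo-6-methoxyphenoxy)prop-2-en-1-yl]-2-methoxyphenyl 2,2-dimethylpropanoate | CC(C)(C)C(=O)Oc1ccc([C@@H](C=C)Oc2c(I)cc(C=O)cc2OC)cc1OC
F4 | step 6 | 4-{(1R)-1-[4-(1,3-dioxolan-2-yl)-2-iodo-6-methoxyphenoxy]prop-2-en-1-yl}-2-methoxyphenyl 2,2-dimethylpropanoate | CC(C)(C)C(=O)Oc1ccc([C@@H](C=C)Oc2c(I)cc(C3OCCO3)cc2OC)cc1OC
F5 | step 6 | 4-[(2R,3S)-5-(1,3-dioxolan-2-yl)-3-(hydroperoxymethyl)-7-methoxy-2,3-dihydro-1-benzofuran-2-yl]-2-methoxyphenyl 2,2-dimethylpropanoate | CC(C)(C)C(=O)Oc1ccc([C@@H]2Oc3c(OC)cc(C4OCCO4)cc3[C@H]2COO)cc1OC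
F6 | step 6 | 4-[(2R,3S)-5-(1,3-dioxolan-2-yl)-3-(hydroxymethyl)-7-methoxy-2,3-dihydro-1-benzofuran-2-yl]-2-methoxyphenyl 2,2-dimethylpropanoate | CC(C)(C)C(=O)Oc1ccc([C@@H]2Oc3c(OC)cc(C4OCCO4)cc3[C@H]2CO)cc1OC
F7 | step 6 | 4-[(2R,3S)-5-(1,3-dioxolan-2-yl)-7-methoxy-3-[(methoxymethoxy)methyl]-2,3-dihydro-1-benzofuran-2-yl]-2-methoxyphenyl 2,2-dimethylpropanoate | CC(C)(C)C(=O)Oc1ccc([C@@H]2Oc3c(OC)cc(C4OCCO4)cc3[C@H]2COCOC)cc1OC
F8 | step 5 | 4-[(1Z)-3-hydroxyprop-1-en-1-yl]-2-methoxyphenyl 2,2-dimethylpropanoate | COc1cc(/C=C\CO)ccc1OC(=O)C(C)(C)C
F9 | step 5 | 4-[(2S,3R)-3-(hydroxymethyl)oxiran-2-yl]-2-methoxyphenyl 2,2-dimethylpropanoate (cis) | CC(C)(C)C(=O)Oc1ccc([C@H]2[C@@H](CO)O2)cc1OC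
F10 | step 11 | 4-[(2R,3S)-5-formyl-3-(hydroxymethyl)-7-methoxy-2,3-dihydro-1-benzofuran-2-yl]-2-methoxyphenyl 2,2-dimethylpropanoate | CC(C)(C)C(=O)Oc1ccc([C@@H]2Oc3c(OC)cc(C=O)cc3[C@H]2CO)cc1OC
F11 | step 11 | 4-[(2R,3S)-5-{(E)-2-[3,5-bis(methoxymethoxy)phenyl]ethenyl}-3-(hydroxymethyl)-7-methoxy-2,3-dihydro-1-benzofuran-2-yl]-2-methoxyphenyl 2,2-dimethylpropanoate | CC(C)(C)C(=O)Oc1ccc([C@@H]2Oc3c(OC)cc(/C=C/c4cc(OCOC)cc(OCOC)c4)cc3[C@H]2CO)cc1OC
F0 | step 4 | none | none
A1 | alternative 1 | (2R)-6-bromo-8-methoxy-2-[3-methoxy-4-(2,2-dimethylpropanoyloxy)phenyl]-2,3-dihydro-4H-chromen-4-one | COc1cc([C@@H]2Oc3c(OC)cc(Br)cc3C(=O)C2)ccc1OC(=O)C(C)(C)C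
A2 | alternative 1 | methyl (2R,3R)-5-bromo-7-methoxy-2-[3-methoxy-4-(2,2-dimethylpropanoyloxy)phenyl]-2,3-dihydro-1-benzofuran-3-carboxylate (trans) | COc1cc([C@@H]2Oc3c(OC)cc(Br)cc3[C@H]2C(=O)OC)ccc1OC(=O)C(C)(C)C
A3 | alternative 2 | methyl 3-[(2S)-1-{[tert-butyl(dimethyl)silyl]oxy}-3-(4-hydroxy-3-methoxyphenyl)propan-2-yl]-4-hydroxy-5-methoxybenzoate | COC(=O)c1cc(OC)c(O)c(c1)[C@H](Cc1ccc(O)c(OC)c1)CO[Si](C)(C)C(C)(C)C
A4 | alternative 2 | methyl 3-[(2S)-1-{[tert-butyl(dimethyl)silyl]oxy}-3-(3-methoxy-4-oxocyclohexa-2,5-dien-1-ylidene)propan-2-yl]-4-hydroxy-5-methoxybenzoate | COC(=O)c1cc(OC)c(O)c(c1)[C@H](C=C1C=CC(=O)C(OC)=C1)CO[Si](C)(C)C(C)(C)C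
A5 | alternative 2 | methyl (2R,3S)-3-({[tert-butyl(dimethyl)silyl]oxy}methyl)-2-(4-hydroxy-3-methoxyphenyl)-7-methoxy-2,3-dihydro-1-benzofuran-5-carboxylate | COc1cc([C@@H]2Oc3c(OC)cc(C(=O)OC)cc3[C@H]2CO[Si](C)(C)C(C)(C)C)ccc1O
A6 | alternative 3 | 2-[3-iodo-5-methoxy-4-({(1R)-1-[3-methoxy-4-(methoxymethoxy)phenyl]prop-2-en-1-yl}oxy)phenyl]-1,3-dioxolane | COCOc1ccc([C@@H](C=C)Oc2c(I)cc(C3OCCO3)cc2OC)cc1OC
A7 | alternative 3 | [(2R,3S)-5-(1,3-dioxolan-2-yl)-7-methoxy-2-[3-methoxy-4-(methoxymethoxy)phenyl]-2,3-dihydro-1-benzofuran-3-yl]methanol | COCOc1ccc([C@@H]2Oc3c(OC)cc(C4OCCO4)cc3[C@H]2CO)cc1OC
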